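**Retrosynthetic overview**

- The target is meso. In each cyclohexane ring the quaternary carbon carries CH3, the ketone carbonyl carbon and the ring carbinol carbon, so it is a latent 2-alkyl-2-methylmalonate. Each exocyclic C=CH–CH2 unit has its chain cis to the carbinol carbon, so it is the syn adduct of a terminal alkyne, an aldehyde and an alkyl group.
- The two 4-methylpent-3-enoyl arms are removed two-directionally (oxidation, cross-metathesis, allyl addition) back to a meso dialdehyde and then a meso diester.
- Key disconnection: the bond between the linker CH2 and the ring B exocyclic CH, together with the ring B bond between carbinol carbon and alkene carbon. Both are made in one nickel-catalysed alkyne–aldehyde–alkylzinc coupling of a ring A homoallylic zinc reagent with the (S)-ynal.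
- Ring A is closed first, from the (R)-ynal, by the same cyclization with vinylzinc; ring B is closed second, in the union step.
- Both antipodal ynals come from one esterase-derived malonate half-ester, by reducing either its acid or its ester group.

Key step: step 13

Assumption: the esterase is taken to leave the (R)-half-ester 4; if the enzyme prefers the other ester group, the two reduction modes (steps 3 and 5) simply exchange branches, because each ynal antipode can be reached from either half-ester antipode.

**Route**

Step 1
Reactants: 1 dimethyl methylmalonate; 2 5-chloropent-1-yne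
Product: 3 dimethyl 2-methyl-2-(pent-4-yn-1-yl)propanedioate
Conditions: NaH (1.1 eq), DMF, 0 °C; then 2, NaI (cat.), 60 °C
Reagents that add atoms: none
Why: Malonic ester alkylation: the stabilized sodium enolate of 1 displaces the primary chloride in an SN2 reaction after in situ halide exchange to the iodide, the far less acidic alkyne C–H stays untouched, and no stereocentre arises because the product is prochiral.

Step 2
Reactants: 3 dimethyl 2-methyl-2-(pent-4-yn-1-yl)propanedioate
Product: 4 (R)-2-(methoxycarbonyl)-2-methylhept-6-ynoic acid
Conditions: pig liver esterase, phosphate buffer pH 7.5, DMSO (cosolvent), 25 °C, pH-stat with aq. NaOH; then HCl to pH 2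
Reagents that add atoms: water O
Why: Enzymatic desymmetrization by ester hydrolysis: the esterase distinguishes the two enantiotopic methoxycarbonyl groups, so the quaternary stereocentre is set by the chiral active site, and the hindered half-ester anion should not be hydrolysed further.

Step 3
Reactants: 4 (R)-2-(methoxycarbonyl)-2-methylhept-6-ynoic acid
Product: 6 methyl (R)-2-(hydroxymethyl)-2-methylhept-6-ynoate, via mixed carbonic anhydride 5 (not isolated)
Conditions: i-BuOCOCl, N-methylmorpholine, THF, −15 °C; then NaBH4, THF/H2O, 0 °C
Reagents that add atoms: none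
Why: Carboxylic acid reduction through a mixed carbonic anhydride: NaBH4 attacks only the activated acyl carbon and leaves the methyl ester and the alkyne (which a borane would hydroborate) intact, and no bond to the quaternary centre is broken, so its configuration is retained.

Step 4
Reactants: 6 methyl (R)-2-(hydroxymethyl)-2-methylhept-6-ynoate
Product: 7 methyl (R)-2-formyl-2-methylhept-6-ynoate
Conditions: Dess–Martin periodinane, CH2Cl2, 0 °C to rt
Reagents that add atoms: none
Why: Dess–Martin oxidation of a neopentyl primary alcohol stops at the aldehyde, which has no α-hydrogen and therefore cannot enolize or racemize.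

Step 5
Reactants: 4 (R)-2-(methoxycarbonyl)-2-methylhept-6-ynoic acid
Product: 9 (S)-2-(hydroxymethyl)-2-methylhept-6-ynoic acid, via lithium carboxylate 8 (not isolated)
Conditions: LiOt-Bu (1.0 eq), THF, 0 °C; then LiBH4 (2.5 eq), THF, 0 to 50 °C; then aq. HCl
Reagents that add atoms: none
Why: Chemoselective LiBH4 ester reduction: a carboxylate is inert to borohydride whereas the methyl ester is reduced, pre-forming the lithium salt with an alkoxide base avoids acyloxyborane and borane formation, and the two carboxyl carbons thereby exchange roles relative to step 3, which opens the antipodal series without touching the stereocentre.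

Step 6
Reactants: 9 (S)-2-(hydroxymethyl)-2-methylhept-6-ynoic acid
Product: 10 methyl (S)-2-(hydroxymethyl)-2-methylhept-6-ynoate
Conditions: Me3SiCHN2, toluene/MeOH, 0 °C to rt
Reagents that add atoms: trimethylsilyldiazomethane C[Si](C)(C)C=[N+]=[N-]
Why: Esterification with a diazoalkane: the acid protonates the reagent and the carboxylate is O-methylated with loss of N2 (methanol removes the silyl group), while the neutral primary alcohol does not react.

Step 7
Reactants: 10 methyl (S)-2-(hydroxymethyl)-2-methylhept-6-ynoate
Product: 11 methyl (S)-2-formyl-2-methylhept-6-ynoate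
Conditions: Dess–Martin periodinane, CH2Cl2, 0 °C to rt
Reagents that add atoms: none
Why: Dess–Martin oxidation as in step 4 gives the non-enolizable antipodal ynal without risk to the quaternary centre.

Step 8
Reactants: 7 methyl (R)-2-formyl-2-methylhept-6-ynoate
Product: 12 methyl (1R,2S,3Z)-2-hydroxy-1-methyl-3-(prop-2-en-1-ylidene)cyclohexane-1-carboxylate (ring A dienol; OH cis to CO2Me, vinyl cis to the carbinol carbon)
Conditions: CH2=CHMgBr/ZnCl2 (1:1, 2.5 eq), THF, 0 °C; Ni(cod)2 (10 mol %), no phosphine; slow addition of 7, 0 °C; aq. NH4Cl
Reagents that add atoms: vinylmagnesium bromide C=C[Mg]Br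
Why: Nickel-catalysed alkylative cyclization of an ynal with an organozinc: oxidative coupling of alkyne and aldehyde on zerovalent nickel gives an oxanickelacyclopentene (6-exo-dig closure of ring A), vinyl transfer from zinc and reductive elimination place the aldehyde carbon and the vinyl group syn across the alkyne (Z), and the carbinol configuration should follow from the quaternary centre because zinc chelation of the α-formyl ester holds the aldehyde oxygen beside the ester, giving OH cis to CO2Me.

Step 9
Reactants: 12 ring A dienol
Product: 13 methyl (1R,2S,3Z)-1-methyl-3-(prop-2-en-1-ylidene)-2-(triethylsilyloxy)cyclohexane-1-carboxylate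
Conditions: Et3SiOTf, 2,6-lutidine, CH2Cl2, −78 to 0 °C
Reagents that add atoms: triethylsilyl trifluoromethanesulfonate CC[Si](CC)(CC)OS(=O)(=O)C(F)(F)F
Why: Silyl ether formation with a silyl triflate and a hindered pyridine base is fast enough for the hindered allylic carbinol and affects neither the diene nor the ester.

Step 10
Reactants: 13 ring A silyl dienol
Product: 15 methyl (1R,2S,3Z)-3-(3-hydroxypropylidene)-1-methyl-2-(triethylsilyloxy)cyclohexane-1-carboxylate, via B-alkyl-9-BBN adduct 14 (not isolated)
Conditions: 9-BBN, THF, 0 °C to rt; then NaBO3·4H2O, THF/H2O, rt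
Reagents that add atoms: sodium perborate [Na+].[Na+].O[B-]1(O)OO[B-](O)(O)OO1
Why: Hydroboration–oxidation with a bulky dialkylborane: 9-BBN places boron on the terminal CH2 of the monosubstituted vinyl group far faster than it attacks the trisubstituted exocyclic alkene, and perborate oxidizes the C–B bond without harming the ester or the silyl ether.

Step 11
Reactants: 15 ring A homoallylic alcohol
Product: 16 methyl (1R,2S,3Z)-3-(3-iodopropylidene)-1-methyl-2-(triethylsilyloxy)cyclohexane-1-carboxylate
Conditions: I2, PPh3, imidazole, CH2Cl2, 0 °C to rt
Reagents that add atoms: iodine II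
Why: Appel-type iodination: the alkoxyphosphonium salt of the primary alcohol is displaced by iodide in an SN2 reaction, and imidazole keeps the medium non-acidic for the silyl ether.

Step 12
Reactants: 16 ring A homoallylic iodide
Product: 17 ring A alkylzinc iodide, {(3Z)-3-[(2S,3R)-3-(methoxycarbonyl)-3-methyl-2-(triethylsilyloxy)cyclohexylidene]propyl}zinc iodide (THF solution, LiCl complex, titrated and used at once)
Conditions: Zn dust (activated with BrCH2CH2Br and Me3SiCl), LiCl, THF, 40 °C
Reagents that add atoms: zinc [Zn]
Why: LiCl-promoted direct insertion of zinc into a primary C–I bond gives a soluble alkylzinc iodide that tolerates the ester and the silyl ether and, being homoallylic, has no easy elimination pathway.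

Step 13
Reactants: 17 ring A alkylzinc iodide; 11 methyl (S)-2-formyl-2-methylhept-6-ynoate
Product: 18 ring A–ring B diester with one free carbinol: ring A as in 16 (1R,2S, OSiEt3), ring B its mirror-image ring (quaternary carbon S, carbinol carbon R, free OH cis to CO2Me), joined by a =CH–CH2–CH2–CH= linker with both exocyclic alkenes Z
Conditions: Ni(cod)2 (15 mol %), no phosphine, THF, 0 °C; 11 added slowly to 17 (1.5 eq); then rt; aq. NH4Cl
Reagents that add atoms: none
Why: Proposed new method: zerovalent nickel should bind the terminal alkyne and the zinc-activated aldehyde of 11 and couple them oxidatively to an oxanickelacyclopentene, after which the alkyl group of 17 passes from zinc to nickel and C–C reductive elimination with retention releases the zinc alkoxide of 18; the closest known reaction type is the nickel-catalysed three-component alkylative cyclization of ynals with simple organozincs (as in step 8), which has not been shown as a fragment union with a functionalized, β-hydrogen-bearing alkylzinc halide. Ring B closes in the 6-exo-dig sense (aldehyde carbon to internal alkyne carbon) while the terminal alkyne carbon bonds to the CH2–Zn carbon of 17. The geometry of the new exocyclic alkene is fixed by the nickelacycle, because carbinol carbon and incoming alkyl are delivered syn across the alkyne. The new carbinol centre is controlled by the adjacent quaternary carbon: with the α-formyl ester chelated to zinc, a chair-like closure with the methyl equatorial and the flat ester axial and gauche to the metal-bound oxygen places OH cis to CO2Me, and since the stereocentres of 17 are remote the outcome should mirror that of step 8. The step needs alkyl transfer to outrun β-hydride elimination and needs the cis face selectivity; the absence of phosphine, the non-enolizable neopentyl aldehyde, the gem-disubstituent assist of the quaternary carbon and the unhindered terminal alkyne serve the first, chelation the second, and the esters and the silyl ether are inert to an alkylzinc halide.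

Step 14
Reactants: 18 ring A–ring B diester with one free carbinol
Product: 19 meso bis(triethylsilyl) diester (both carbinols as OSiEt3, each cis to its CO2Me; both alkenes Z)
Conditions: Et3SiOTf, 2,6-lutidine, CH2Cl2, −78 to 0 °C
Reagents that add atoms: triethylsilyl trifluoromethanesulfonate CC[Si](CC)(CC)OS(=O)(=O)C(F)(F)F
Why: Silylation as in step 9 makes the two halves constitutionally equal, so that the compound becomes meso and all later steps can run two-directionally.

Step 15
Reactants: 19 meso bis(triethylsilyl) diester
Product: 20 meso bis(triethylsilyl) diol (both CO2Me reduced to CH2OH)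
Conditions: i-Bu2AlH (6 eq), CH2Cl2, −78 to −20 °C; aq. KNaC4H4O6
Reagents that add atoms: none
Why: Ester reduction with excess i-Bu2AlH takes both neopentyl esters to the primary alcohols in one operation, the aluminium alkoxides at low temperature should not provoke silyl migration, and the alkenes are inert.

Step 16
Reactants: 20 meso bis(triethylsilyl) diol
Product: 21 meso bis(triethylsilyl) dialdehyde
Conditions: Dess–Martin periodinane, NaHCO3, CH2Cl2, 0 °C to rt
Reagents that add atoms: none
Why: Buffered Dess–Martin oxidation gives the two α-quaternary aldehydes, which cannot enolize, and leaves the silyl ethers and alkenes untouched.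

Step 17
Reactants: 21 meso bis(triethylsilyl) dialdehyde
Product: 22 bis(1-hydroxybut-3-en-1-yl) compound (mixture at the two new carbinol carbons)
Conditions: CH2=CHCH2MgBr (4 eq), Et2O/THF, −78 to 0 °C; aq. NH4Cl
Reagents that add atoms: allylmagnesium bromide C=CC[Mg]Br
Why: Grignard addition: allylmagnesium bromide is reactive enough for hindered α-quaternary aldehydes, and the two new carbinol centres are formed without control, which is immaterial because they are oxidized in step 19.

Step 18
Reactants: 22 bis(1-hydroxybut-3-en-1-yl) compound
Product: 23 bis(1-hydroxy-4-methylpent-3-en-1-yl) compound (mixture at the two side-chain carbinol carbons)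
Conditions: 2-methyl-2-butene (large excess), second-generation Grubbs catalyst RuCl2(=CHPh)(PCy3)(H2IMes) (5 mol %), CH2Cl2, 40 °C, sealed vessel
Reagents that add atoms: 2-methyl-2-butene CC=C(C)C
Why: Olefin cross-metathesis on a ruthenium carbene: each monosubstituted terminal alkene exchanges its CH2 for the isopropylidene group of the excess 2-methyl-2-butene, whereas the trisubstituted exocyclic alkenes do not enter the catalytic cycle.

Step 19
Reactants: 23 bis(1-hydroxy-4-methylpent-3-en-1-yl) compound
Product: 24 meso bis(triethylsilyl) diketone (both arms 4-methylpent-3-enoyl)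
Conditions: Dess–Martin periodinane, NaHCO3, CH2Cl2, 0 °C
Reagents that add atoms: none
Why: Buffered Dess–Martin oxidation converts the secondary homoallylic alcohols into β,γ-unsaturated ketones under neutral conditions that should not move the prenyl double bond into conjugation and cannot epimerize the quaternary α-carbons.

Step 20
Reactants: 24 meso bis(triethylsilyl) diketone
Product: 25 CNP0297042.2 (target)
Conditions: HF·pyridine, pyridine, THF, 0 °C to rt
Reagents that add atoms: none
Why: Fluoride-mediated desilylation under buffered, non-basic conditions cleaves both triethylsilyl ethers while avoiding the retro-aldol cleavage of the β-hydroxy ketones and the conjugation of the β,γ-enones that a basic fluoride source could cause.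

**Compound list**

1 | dimethyl methylmalonate | COC(=O)C(C)C(=O)OC | starting material
2 | 5-chloropent-1-yne | C#CCCCCl | starting material
3 | dimethyl 2-methyl-2-(pent-4-yn-1-yl)propanedioate | COC(=O)C(C)(CCCC#C)C(=O)OC | intermediate
4 | (R)-2-(methoxycarbonyl)-2-methylhept-6-ynoic acid | COC(=O)[C@](C(=O)O)(C)CCCC#C | intermediate
5 | mixed isobutyl carbonic anhydride of 4 | COC(=O)[C@](C(=O)OC(=O)OCC(C)C)(C)CCCC#C | intermediate
6 | methyl (R)-2-(hydroxymethyl)-2-methylhept-6-ynoate | COC(=O)[C@](CO)(C)CCCC#C | intermediate
7 | methyl (R)-2-formyl-2-methylhept-6-ynoate | COC(=O)[C@](C=O)(C)CCCC#C | intermediate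
8 | lithium (R)-2-(methoxycarbonyl)-2-methylhept-6-ynoate | [Li+].COC(=O)[C@](C(=O)[O-])(C)CCCC#C | intermediate
9 | (S)-2-(hydroxymethyl)-2-methylhept-6-ynoic acid | OC(=O)[C@@](CO)(C)CCCC#C | intermediate
10 | methyl (S)-2-(hydroxymethyl)-2-methylhept-6-ynoate | COC(=O)[C@@](CO)(C)CCCC#C | intermediate
11 | methyl (S)-2-formyl-2-methylhept-6-ynoate | COC(=O)[C@@](C=O)(C)CCCC#C | intermediate
12 | methyl (1R,2S,3Z)-2-hydroxy-1-methyl-3-(prop-2-en-1-ylidene)cyclohexane-1-carboxylate | COC(=O)[C@]1(C)CCC/C(=C/C=C)[C@@H]1O | intermediate
13 | methyl (1R,2S,3Z)-1-methyl-3-(prop-2-en-1-ylidene)-2-(triethylsilyloxy)cyclohexane-1-carboxylate | COC(=O)[C@]1(C)CCC/C(=C/C=C)[C@@H]1O[Si](CC)(CC)CC | intermediate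
14 | B-alkyl-9-borabicyclo[3.3.1]nonane adduct of 13 (boron on the terminal carbon) | COC(=O)[C@]1(C)CCC/C(=C/CCB2C3CCCC2CCC3)[C@@H]1O[Si](CC)(CC)CC | intermediate
15 | methyl (1R,2S,3Z)-3-(3-hydroxypropylidene)-1-methyl-2-(triethylsilyloxy)cyclohexane-1-carboxylate | COC(=O)[C@]1(C)CCC/C(=C/CCO)[C@@H]1O[Si](CC)(CC)CC | intermediate
16 | methyl (1R,2S,3Z)-3-(3-iodopropylidene)-1-methyl-2-(triethylsilyloxy)cyclohexane-1-carboxylate | COC(=O)[C@]1(C)CCC/C(=C/CCI)[C@@H]1O[Si](CC)(CC)CC | intermediate
17 | ring A alkylzinc iodide (zinc on the former CH2I carbon of 16) | COC(=O)[C@]1(C)CCC/C(=C/CC[Zn]I)[C@@H]1O[Si](CC)(CC)CC | intermediate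
18 | ring A–ring B diester, ring A carbinol as OSiEt3, ring B carbinol free, both alkenes Z | COC(=O)[C@]1(C)CCC/C(=C/CC/C=C2/CCC[C@](C)(C(=O)OC)[C@@H]2O)[C@@H]1O[Si](CC)(CC)CC | intermediate
19 | meso bis(triethylsilyl) diester | COC(=O)[C@]1(C)CCC/C(=C/CC/C=C2/CCC[C@](C)(C(=O)OC)[C@@H]2O[Si](CC)(CC)CC)[C@@H]1O[Si](CC)(CC)CC | intermediate
20 | meso bis(triethylsilyl) diol | OC[C@]1(C)CCC/C(=C/CC/C=C2/CCC[C@](C)(CO)[C@@H]2O[Si](CC)(CC)CC)[C@@H]1O[Si](CC)(CC)CC | intermediate
21 | meso bis(triethylsilyl) dialdehyde | O=C[C@]1(C)CCC/C(=C/CC/C=C2/CCC[C@](C)(C=O)[C@@H]2O[Si](CC)(CC)CC)[C@@H]1O[Si](CC)(CC)CC | intermediate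
22 | bis(1-hydroxybut-3-en-1-yl) compound, side-chain carbinols unassigned | C=CCC(O)[C@]1(C)CCC/C(=C/CC/C=C2/CCC[C@](C)(C(O)CC=C)[C@@H]2O[Si](CC)(CC)CC)[C@@H]1O[Si](CC)(CC)CC | intermediate
23 | bis(1-hydroxy-4-methylpent-3-en-1-yl) compound, side-chain carbinols unassigned | CC(C)=CCC(O)[C@]1(C)CCC/C(=C/CC/C=C2/CCC[C@](C)(C(O)CC=C(C)C)[C@@H]2O[Si](CC)(CC)CC)[C@@H]1O[Si](CC)(CC)CC | intermediate
24 | meso bis(triethylsilyl) diketone | CC(C)=CCC(=O)[C@]1(C)CCC/C(=C/CC/C=C2/CCC[C@](C)(C(=O)CC=C(C)C)[C@@H]2O[Si](CC)(CC)CC)[C@@H]1O[Si](CC)(CC)CC | intermediate
25 | CNP0297042.2, meso diol diketone (ring A 1R,2S; ring B 1S,2R; both alkenes Z) | CC(C)=CCC(=O)[C@]1(C)CCC/C(=C/CC/C=C2/CCC[C@](C)(C(=O)CC=C(C)C)[C@@H]2O)[C@@H]1O | target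

**Step count**

Total steps: 20. Longest linear sequence: 17 steps (steps 1–4 and 8–20).

**Steps most likely to fail**

1. Step 13. The alkylnickel intermediate may lose a β-hydrogen before C–C reductive elimination, so that ring B closes without being joined to ring A, or the closure may show poor facial selectivity at the new carbinol carbon. The fallback uses known chemistry, sets out from iodide 16 and ynal 11 and rejoins the route at 19.
 - Ynal 11 is cyclized with vinylzinc chloride exactly as in step 8 to the mirror-image dienol, methyl (1S,2R,3Z)-2-hydroxy-1-methyl-3-(prop-2-en-1-ylidene)cyclohexane-1-carboxylate F1.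
 - F1 is silylated (Et3SiOTf, 2,6-lutidine) to its triethylsilyl ether F2, which is ozonized (O3, CH2Cl2/MeOH, −78 °C; Me2S) to the ring B α-silyloxy ketone, methyl (1S,2S)-1-methyl-3-oxo-2-(triethylsilyloxy)cyclohexane-1-carboxylate F3.
 - Iodide 16 is homologated by one carbon by alkylating methylenetriphenylphosphorane (Ph3P=CH2, THF) to the ring A butylidene triphenylphosphonium iodide F4.
 - The ylide of F4 (KN(SiMe3)2, THF, −78 °C) is condensed with F3 in a Wittig reaction. Unstabilized ylides are known to place their chain cis to the oxygen-bearing carbon of α-alkoxy ketones, which is the required Z geometry, so the product should be 19 directly.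

2. Step 8. Direct transfer of vinyl from zinc or residual magnesium to the aldehyde may outrun the slower six-membered nickelacycle formation, and the conjugated diene product may be consumed by oligomerization on zerovalent nickel. The fallback sets out from ynal 7 and rejoins at alcohol 15.
 - 7 is cyclized reductively (Ni(cod)2, PBu3, Et3SiH, THF), a known ynal reaction that delivers hydrogen instead of a carbon group and gives the carbinol directly as its silyl ether, methyl (1R,2S)-1-methyl-3-methylidene-2-(triethylsilyloxy)cyclohexane-1-carboxylate F5.
 - Ozonolysis (O3; Me2S) gives the ring A α-silyloxy ketone, methyl (1R,2R)-1-methyl-3-oxo-2-(triethylsilyloxy)cyclohexane-1-carboxylate F6.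
 - A Wittig reaction with the ylide of [3-(4-methoxybenzyloxy)propyl]triphenylphosphonium bromide (KN(SiMe3)2, THF) installs the chain cis to the silyloxy carbon, giving the (Z)-4-methoxybenzyl ether F7.
 - Oxidative removal of the 4-methoxybenzyl group (DDQ, CH2Cl2/pH 7 buffer) releases 15.

3. Step 2. The esterase may discriminate the enantiotopic ester groups incompletely, and the shortfall would be carried forward as the chiral diastereomer of every ring A–ring B compound. The fallback sets out from diester 3 and rejoins at 4.
 - Half-saponification (KOH, 1.0 eq, MeOH) gives the racemic half-ester F8.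
 - Classical resolution by crystallization with the appropriate enantiomer of 1-phenylethylamine gives the diastereomerically pure ammonium salt F9 of the (R)-acid; acidification returns 4.
 - The acid recovered from the mother liquor is not wasted, because each half-ester antipode can feed either ynal.

**Further compounds**

F1 | step 13 | methyl (1S,2R,3Z)-2-hydroxy-1-methyl-3-(prop-2-en-1-ylidene)cyclohexane-1-carboxylate | COC(=O)[C@@]1(C)CCC/C(=C/C=C)[C@H]1O
F2 | step 13 | methyl (1S,2R,3Z)-1-methyl-3-(prop-2-en-1-ylidene)-2-(triethylsilyloxy)cyclohexane-1-carboxylate | COC(=O)[C@@]1(C)CCC/C(=C/C=C)[C@H]1O[Si](CC)(CC)CC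
F3 | step 13 | methyl (1S,2S)-1-methyl-3-oxo-2-(triethylsilyloxy)cyclohexane-1-carboxylate | COC(=O)[C@@]1(C)CCCC(=O)[C@H]1O[Si](CC)(CC)CC
F4 | step 13 | {(4Z)-4-[(2S,3R)-3-(methoxycarbonyl)-3-methyl-2-(triethylsilyloxy)cyclohexylidene]butyl}triphenylphosphonium iodide | COC(=O)[C@]1(C)CCC/C(=C/CCC[P+](c2ccccc2)(c2ccccc2)c2ccccc2)[C@@H]1O[Si](CC)(CC)CC.[I-]
F5 | step 8 | methyl (1R,2S)-1-methyl-3-methylidene-2-(triethylsilyloxy)cyclohexane-1-carboxylate | COC(=O)[C@]1(C)CCCC(=C)[C@@H]1O[Si](CC)(CC)CC
F6 | step 8 | methyl (1R,2R)-1-methyl-3-oxo-2-(triethylsilyloxy)cyclohexane-1-carboxylate | COC(=O)[C@]1(C)CCCC(=O)[C@@H]1O[Si](CC)(CC)CC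
F7 | step 8 | methyl (1R,2S,3Z)-3-[3-(4-methoxybenzyloxy)propylidene]-1-methyl-2-(triethylsilyloxy)cyclohexane-1-carboxylate | COC(=O)[C@]1(C)CCC/C(=C/CCOCc2ccc(OC)cc2)[C@@H]1O[Si](CC)(CC)CC
F8 | step 2 | racemic 2-(methoxycarbonyl)-2-methylhept-6-ynoic acid | COC(=O)C(C)(CCCC#C)C(=O)O
F9 | step 2 | 1-phenylethylammonium (R)-2-(methoxycarbonyl)-2-methylhept-6-ynoate (one diastereomer; amine stereocentre left unspecified in the SMILES) | COC(=O)[C@](C(=O)[O-])(C)CCCC#C.CC([NH3+])c1ccccc1
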